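A direct plan would build ring A from an open chain and attach ring B last. The quaternary hydroxy ester A1 would come from two successive chelate-controlled dianion alkylations. It would be oxidised, C-acylated twice to the triacylmethane A2, closed by Dieckmann condensation to the cyclic triketone A3 and joined to ring B through a Mannich/Michael one-carbon bridge.
Its weakest steps would be:
- the second dianion alkylation, because facial selectivity on a tetrasubstituted enolate would fix the final ee;
- the acylation/Dieckmann sequence on a non-enolisable β-keto ester, because retro-Claisen cleavage would threaten it and it would spend about six steps on one ring;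
- the bridging, because the methylidene triketone could self-condense and bridged dimers could exchange halves.

Ring A (the cyclohexadienone with the C4 methyl/prenyl quaternary carbon) and ring B (the arene) carry the same acetyl, prenyl, three oxygen and bridge substituents in the same order; they differ only by the C4 methyl group. The target is therefore the mono-C-methyl derivative of an achiral, C2-symmetric bis(prenylphloroacetophenone)methane, and the route rests on the C4–CH3 bond. One enantioselective dearomative C-methylation of that dimer would create the quaternary stereocentre and the difference between the two rings in a single operation. No open-chain quaternary centre, no acylation/ring-closure sequence and no cross-coupling of two different halves through the methylene bridge would then be needed.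

Key step: step 3

Remark: tautomers of the enolised β-triketone ring are treated as one compound, and the alkaloid series of the ammonium salt (cinchonidinium or its pseudoenantiomer cinchoninium) that leads to the 4R centre is assumed to be fixed by a short screen of both.

Step 1
Reactants: 1 1-(2,4,6-trihydroxyphenyl)ethan-1-one (phloroacetophenone); 2 1-bromo-3-methylbut-2-ene (prenyl bromide)
Product: 3 1-[2,4,6-trihydroxy-3-(3-methylbut-2-en-1-yl)phenyl]ethan-1-one
Conditions: 1 (2 equiv), 2 (1 equiv, slow addition), 5% aq. KOH, 0 °C → rt, Ar; 1 M HCl; chromatography (excess 1 recovered)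
Reagents that add atoms: none
Why: SN2 C-prenylation of the ambident phloroglucinol phenoxide should be favoured over O-alkylation in water, the two free ring carbons of 1 are equivalent, and the excess of 1 limits a second prenylation.

Step 2
Reactants: 3 1-[2,4,6-trihydroxy-3-(3-methylbut-2-en-1-yl)phenyl]ethan-1-one (two molecules)
Product: 6 bis[3-acetyl-2,4,6-trihydroxy-5-(3-methylbut-2-en-1-yl)phenyl]methane, via hydroxymethyl adduct 4 (not isolated), via ortho-quinone methide 5 (not isolated)
Conditions: 37% aq. HCHO (0.5 equiv), KOH (20 mol%), MeOH/H2O, 0 °C → rt, Ar; 1 M HCl; crystallisation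
Reagents that add atoms: formaldehyde, C=O
Why: Lederer–Manasse hydroxymethylation at the only free ring carbon of 3 gives 4, which loses hydroxide to the ortho-quinone methide 5; a second phenoxide of 3 then adds in a Michael addition and re-aromatises, and since 3 has a single free position the sequence must stop at the symmetric methylene-bridged dimer.

Step 3
Reactants: 6 bis[3-acetyl-2,4,6-trihydroxy-5-(3-methylbut-2-en-1-yl)phenyl]methane
Product: 7 (4R)-2-acetyl-6-{[3-acetyl-2,4,6-trihydroxy-5-(3-methylbut-2-en-1-yl)phenyl]methyl}-3,5-dihydroxy-4-methyl-4-(3-methylbut-2-en-1-yl)cyclohexa-2,5-dien-1-one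
Conditions: O(9)-allyl-N-(9-anthracenylmethyl)cinchonidinium bromide (10 mol%), CsOH·H2O (2.2 equiv), MeI (0.7 equiv), toluene/MTBE, −40 → −10 °C, Ar; 1 M HCl; chromatography (6 recovered)
Reagents that add atoms: iodomethane, CI
Why: Proposed new method: under solid–liquid phase transfer the phenoxide of one ring of 6 is carried into the organic phase as a tight ion pair with the chiral ammonium cation and attacks MeI in an SN2 C-alkylation at its prenyl-bearing carbon (C5 of the aryl unit, C4 of 7), after which the initial cyclohexadienone tautomerises to the enolised β-triketone; the closest known reaction types are the phase-transfer C-methylation of indanone and β-keto ester enolates under cinchona ammonium salts and the cinchona-ammonium alkylative dearomatisation of acylphloroglucinols with Michael acceptors, neither of which has been shown for MeI on a phloroglucinol ring. No ring is closed: the step forms only the C4–CH3 bond and thereby turns an achiral C2-symmetric bis-arene into the unsymmetrical target. The single stereocentre is set by the cation, which should cover one face of the planar anion, anchored between the hydrogen-bonded acetyl edge and the bulky arylmethyl edge, so that MeI enters from the open face. Ring selectivity is not needed because the two rings are homotopic; site selectivity for C5 over the bridge-bearing C1 should follow from shielding of C1 by the orthogonal partner ring and its inter-ring O–H···O bonds, and attack at the acetyl-bearing C3 would destroy the vinylogous acid conjugation. C- over O-methylation is expected because MeI is a soft electrophile and every phenoxide oxygen is hydrogen-bonded to the acetyl group or to the partner ring, and methylation of the second ring is held back by limiting MeI, with unreacted 6 recycled.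

**Compound list**

1 | 1-(2,4,6-trihydroxyphenyl)ethan-1-one (phloroacetophenone) | CC(=O)c1c(O)cc(O)cc1O | starting material
2 | 1-bromo-3-methylbut-2-ene (prenyl bromide) | CC(C)=CCBr | starting material
3 | 1-[2,4,6-trihydroxy-3-(3-methylbut-2-en-1-yl)phenyl]ethan-1-one | CC(=O)c1c(O)cc(O)c(CC=C(C)C)c1O | intermediate
4 | 1-[2,4,6-trihydroxy-3-(hydroxymethyl)-5-(3-methylbut-2-en-1-yl)phenyl]ethan-1-one | CC(=O)c1c(O)c(CO)c(O)c(CC=C(C)C)c1O | intermediate
5 | 2-acetyl-3,5-dihydroxy-6-methylidene-4-(3-methylbut-2-en-1-yl)cyclohexa-2,4-dien-1-one | CC(=O)C1=C(O)C(CC=C(C)C)=C(O)C(=C)C1=O | intermediate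
6 | bis[3-acetyl-2,4,6-trihydroxy-5-(3-methylbut-2-en-1-yl)phenyl]methane | CC(=O)c1c(O)c(CC=C(C)C)c(O)c(Cc2c(O)c(CC=C(C)C)c(O)c(C(C)=O)c2O)c1O | intermediate
7 | (4R)-2-acetyl-6-{[3-acetyl-2,4,6-trihydroxy-5-(3-methylbut-2-en-1-yl)phenyl]methyl}-3,5-dihydroxy-4-methyl-4-(3-methylbut-2-en-1-yl)cyclohexa-2,5-dien-1-one | CC(=O)C1=C(O)[C@](C)(CC=C(C)C)C(O)=C(Cc2c(O)c(CC=C(C)C)c(O)c(C(C)=O)c2O)C1=O | target

Total steps: 3. Longest linear sequence: 3.

Steps most likely to fail:

- **Step 3 (key step).** Facial discrimination by the chiral cation may be poor, and O-methylation may compete in the weakly solvating organic phase. The fallback sets out from 6. The classical C-methylation of acylphloroglucinols in a protic medium (NaOMe, MeI limiting, MeOH, 0 °C → rt) favours C- over O-alkylation and should give racemic 2-acetyl-6-{[3-acetyl-2,4,6-trihydroxy-5-(3-methylbut-2-en-1-yl)phenyl]methyl}-3,5-dihydroxy-4-methyl-4-(3-methylbut-2-en-1-yl)cyclohexa-2,5-dien-1-one F1. Preparative chromatography on a chiral stationary phase would then remove the (4S)-enantiomer F2, and the route is rejoined at 7.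

- **Step 1.** Over-alkylation of the phloroglucinol nucleus (a second C-prenylation at the remaining free ring carbon, or O-prenylation) may erode the mono-prenyl product. The fallback sets out from 1 and reverses the order of bridging and prenylation. Compound 1 (3 equiv) with 37% aq. HCHO and catalytic KOH in MeOH/H2O should give bis(3-acetyl-2,4,6-trihydroxyphenyl)methane F3, in which each ring keeps a single free ring carbon. Double C-prenylation with 2 (2.2 equiv) in cold aq. KOH would then rejoin the route at 6.

- **Step 2.** The hydroxymethyl adduct may accumulate, or the quinone methide may be captured by solvent instead of by the second phenoxide, with oxidative darkening of the phenoxide solution. The fallback sets out from 3 and separates electrophile formation from coupling. A Mannich reaction of 3 with aq. Me2NH and aq. HCHO in EtOH should give 1-{3-[(dimethylamino)methyl]-2,4,6-trihydroxy-5-(3-methylbut-2-en-1-yl)phenyl}ethan-1-one F4. Heating F4 with one further equivalent of 3 in 1,4-dioxane at 80 °C under an argon sweep should release the quinone methide by loss of Me2NH and rejoin the route at 6.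

**Further compounds**

F1 | step 3 | racemic 2-acetyl-6-{[3-acetyl-2,4,6-trihydroxy-5-(3-methylbut-2-en-1-yl)phenyl]methyl}-3,5-dihydroxy-4-methyl-4-(3-methylbut-2-en-1-yl)cyclohexa-2,5-dien-1-one | CC(=O)C1=C(O)C(C)(CC=C(C)C)C(O)=C(Cc2c(O)c(CC=C(C)C)c(O)c(C(C)=O)c2O)C1=O
F2 | step 3 | (4S)-2-acetyl-6-{[3-acetyl-2,4,6-trihydroxy-5-(3-methylbut-2-en-1-yl)phenyl]methyl}-3,5-dihydroxy-4-methyl-4-(3-methylbut-2-en-1-yl)cyclohexa-2,5-dien-1-one | CC(=O)C1=C(O)[C@@](C)(CC=C(C)C)C(O)=C(Cc2c(O)c(CC=C(C)C)c(O)c(C(C)=O)c2O)C1=O
F3 | step 1 | bis(3-acetyl-2,4,6-trihydroxyphenyl)methane | CC(=O)c1c(O)cc(O)c(Cc2c(O)cc(O)c(C(C)=O)c2O)c1O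
F4 | step 2 | 1-{3-[(dimethylamino)methyl]-2,4,6-trihydroxy-5-(3-methylbut-2-en-1-yl)phenyl}ethan-1-one | CC(=O)c1c(O)c(CN(C)C)c(O)c(CC=C(C)C)c1O
A1 | direct plan | ethyl (2S,3S)-3-hydroxy-2-methyl-2-(3-methylbut-2-en-1-yl)butanoate | C[C@H](O)[C@](C)(CC=C(C)C)C(=O)OCC
A2 | direct plan | ethyl (2S)-4-acetyl-2-methyl-2-(3-methylbut-2-en-1-yl)-3,5-dioxohexanoate | CC(=O)C(C(C)=O)C(=O)[C@](C)(CC=C(C)C)C(=O)OCC
A3 | direct plan | (4R)-2-acetyl-3,5-dihydroxy-4-methyl-4-(3-methylbut-2-en-1-yl)cyclohexa-2,5-dien-1-one | CC(=O)C1=C(O)[C@](C)(CC=C(C)C)C(O)=CC1=O
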